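## Retrosynthetic overview

1. Target 32 ⇐ (step 18) hydrogenolysis of five benzyl ethers and one aryl C–Cl bond of the protected 5-chloro-4-arylisoflavan 31.
2. 31 ⇐ (step 17) formal insertion of 5-(benzyloxy)-3-chlorobenzyne (from silyl triflate 7) into the benzylic C–O bond of cis-2,3-diaryloxetane 27. This makes the aryl–O1 and C4–C4a bonds of the isoflavan and its C4 stereocentre in one operation, the aryne carbons becoming C8a and C4a.
3. Enabling feature: O1 and C4 of the dihydropyran ring are 1,3-related through C2–C3 and can be tied into an oxetane. C4 is benzylic to ring A of the flavanone (flanked by its 5-O and 7-O, para to its ring oxygen), so this C–O bond ionises once the oxygen is arylated. The benzo ring of the isoflavan carries only H at C5, C6 and C8, so its C4a–C8a edge can come from an aryne, with a removable chlorine at C5 beside the triple bond to steer the oxygen to C8a.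
4. 27 ⇐ oxetane closure with the flavanone carbonyl held as the flavan-4-ol (steps 14–16) ⇐ Evans syn aldol (step 13, sets C3) of arylacetyl imide 15 with 6-formyl tri-O-benzylnaringenin 20.
5. Ring order: flavanone rings from (2S)-naringenin (chiral pool, supplies C2) → temporary oxetane (step 15) → dihydropyran ring of the isoflavan, closed onto the aryne-derived benzo ring (step 17).

Key step: step 17

Assumption: (2S)-naringenin is taken as the commercial single enantiomer; because a flavanone epimerises at C2 by reversible ring opening in base, every step run while the chromanone carbonyl is present is neutral or only weakly basic.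

## Route

Step 1
Reactants: 1 4-(benzyloxy)phenol
Product: 2 4-(benzyloxy)-2-chlorophenol
Conditions: SO2Cl2 (1 equiv), i-Bu2NH (cat.), toluene, 70 °C
Reagents that add atoms: sulfuryl chloride ClS(Cl)(=O)=O
Why: Electrophilic aromatic chlorination ortho to the free hydroxyl (para position blocked), the amine-catalysed sulfuryl chloride protocol being ortho-selective for phenols.

Step 2
Reactants: 2 4-(benzyloxy)-2-chlorophenol
Product: 3 4-(benzyloxy)-2-bromo-6-chlorophenol
Conditions: NBS, MeCN, 0 °C → rt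
Reagents that add atoms: N-bromosuccinimide O=C1CCC(=O)N1Br
Why: Electrophilic bromination at the only remaining position ortho to the phenolic hydroxyl, which outranks the benzyl ether as director.

Step 3
Reactants: 3 4-(benzyloxy)-2-bromo-6-chlorophenol
Product: 7 4-(benzyloxy)-2-chloro-6-(trimethylsilyl)phenyl trifluoromethanesulfonate, via trimethylsilyl ether 4 (not isolated), via aryllithium 5 (not isolated), via lithium phenoxide 6 (not isolated)
Conditions: HMDS, THF, 65 °C, evaporate; n-BuLi, THF, −78 °C → rt; Tf2O, −78 °C → rt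
Reagents that add atoms: hexamethyldisilazane C[Si](C)(C)N[Si](C)(C)C; trifluoromethanesulfonic anhydride O=S(=O)(OS(=O)(=O)C(F)(F)F)C(F)(F)F
Why: O-Silylation, bromine–lithium exchange (faster than any reaction of the C–Cl bond or the benzyl ether at −78 °C), retro-Brook 1,3-shift of silicon from oxygen to carbon and O-triflation of the phenoxide, the standard sequence to 2-silylaryl triflates.

Step 4
Reactants: 8 2,6-dimethoxyphenol
Product: 9 2-(benzyloxy)-1,3-dimethoxybenzene
Conditions: BnBr, K2CO3, DMF, 60 °C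
Reagents that add atoms: benzyl bromide BrCc1ccccc1
Why: Williamson ether synthesis on a simple phenol.

Step 5
Reactants: 9 2-(benzyloxy)-1,3-dimethoxybenzene
Product: 10 3-(benzyloxy)-1-bromo-2,4-dimethoxybenzene
Conditions: NBS, MeCN, 0 °C → rt
Reagents that add atoms: N-bromosuccinimide O=C1CCC(=O)N1Br
Why: Electrophilic bromination para to one methoxy and ortho to the other, the site preferred in 1,2,3-trialkoxybenzenes because the central alkoxy group is twisted out of conjugation.

Step 6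
Reactants: 10 3-(benzyloxy)-1-bromo-2,4-dimethoxybenzene
Product: 11 tert-butyl 2-[3-(benzyloxy)-2,4-dimethoxyphenyl]acetate
Conditions: BrZnCH2CO2t-Bu, Pd(dba)2 (cat.), P(t-Bu)3 (cat.), THF, rt
Reagents that add atoms: tert-butyl 2-(bromozincio)acetate Br[Zn]CC(=O)OC(C)(C)C
Why: Palladium-catalysed α-arylation of a Reformatsky (zinc ester enolate) reagent, a Negishi-type coupling that tolerates the ethers.

Step 7
Reactants: 11 tert-butyl 2-[3-(benzyloxy)-2,4-dimethoxyphenyl]acetate
Product: 12 2-[3-(benzyloxy)-2,4-dimethoxyphenyl]acetic acid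
Conditions: CF3CO2H/CH2Cl2 (1:4), 0 °C
Reagents that add atoms: none
Why: Acidolysis of the tert-butyl ester with loss of isobutene, the aryl benzyl ether surviving dilute acid at 0 °C.

Step 8
Reactants: 12 2-[3-(benzyloxy)-2,4-dimethoxyphenyl]acetic acid; 13 (S)-4-benzyloxazolidin-2-one
Product: 15 (S)-4-benzyl-3-{2-[3-(benzyloxy)-2,4-dimethoxyphenyl]acetyl}oxazolidin-2-one, via mixed pivalic anhydride 14 (not isolated)
Conditions: PivCl, Et3N, THF, −20 °C; then 13, LiCl, rt
Reagents that add atoms: none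
Why: N-Acylation of the oxazolidinone through the mixed pivalic anhydride under LiCl/amine activation, which leaves the stereocentre of the auxiliary untouched.

Step 9
Reactants: 16 (2S)-naringenin
Product: 17 (2S)-7-(benzyloxy)-2-[4-(benzyloxy)phenyl]-5-hydroxychroman-4-one
Conditions: BnOH (2.2 equiv), PPh3, DIAD, THF, 0 °C → rt
Reagents that add atoms: benzyl alcohol OCc1ccccc1
Why: Mitsunobu etherification of the two acidic, non-chelated phenols (7-OH and 4'-OH) under neutral conditions, the hydrogen-bonded 5-OH staying free and the base-labile C2 centre untouched.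

Step 10
Reactants: 17 (2S)-7-(benzyloxy)-2-[4-(benzyloxy)phenyl]-5-hydroxychroman-4-one
Product: 18 (2S)-7-(benzyloxy)-2-[4-(benzyloxy)phenyl]-5-hydroxy-6-iodochroman-4-one
Conditions: NIS (1.05 equiv), DMF, rt, dark
Reagents that add atoms: N-iodosuccinimide O=C1CCC(=O)N1I
Why: Electrophilic iodination ortho to the free, chelated 5-hydroxyl (C6), the site preference established for 5-hydroxy-7-alkoxyflavonoids under neutral N-iodosuccinimide conditions.

Step 11
Reactants: 18 (2S)-7-(benzyloxy)-2-[4-(benzyloxy)phenyl]-5-hydroxy-6-iodochroman-4-one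
Product: 19 (2S)-5,7-bis(benzyloxy)-2-[4-(benzyloxy)phenyl]-6-iodochroman-4-one
Conditions: BnBr, Ag2O, DMF, rt, dark
Reagents that add atoms: benzyl bromide BrCc1ccccc1
Why: Silver-oxide-mediated O-benzylation (Williamson type) of the hindered chelated phenol without soluble base, so that retro-oxa-Michael opening of the flavanone is avoided.

Step 12
Reactants: 19 (2S)-5,7-bis(benzyloxy)-2-[4-(benzyloxy)phenyl]-6-iodochroman-4-one
Product: 20 (2S)-5,7-bis(benzyloxy)-2-[4-(benzyloxy)phenyl]-4-oxochroman-6-carbaldehyde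
Conditions: CO (1 atm), Bu3SnH (slow addition), Pd(PPh3)4 (cat.), toluene, 50 °C
Reagents that add atoms: carbon monoxide [C-]#[O+]
Why: Palladium-catalysed reductive carbonylation (formylation) of the aryl iodide by oxidative addition, CO insertion and hydride transfer from the tin hydride under neutral conditions.

Step 13
Reactants: 15 (S)-4-benzyl-3-{2-[3-(benzyloxy)-2,4-dimethoxyphenyl]acetyl}oxazolidin-2-one; 20 (2S)-5,7-bis(benzyloxy)-2-[4-(benzyloxy)phenyl]-4-oxochroman-6-carbaldehyde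
Product: 23 syn-aldol adduct (4S)-4-benzyl-3-[(2S,3S)-2-aryl-3-(flavanon-6-yl)-3-hydroxypropanoyl]oxazolidin-2-one, via boron enolate 21 (not isolated), via boron aldolate 22 (not isolated)
Conditions: 15 (1.3 equiv), Bu2BOTf, i-Pr2NEt, CH2Cl2, −78 → 0 °C; then 20, −78 → 0 °C; pH 7 buffer, MeOH, H2O2, 0 °C
Reagents that add atoms: none
Why: Evans syn aldol reaction through the (Z)-boron enolate and a chair Zimmerman–Traxler transition state, in which the (S)-benzyl auxiliary fixes the enolate face and thereby the aryl-bearing α-carbon (the future C3 of the isoflavan), while the carbinol carbon is a stereocentre that is erased in step 17.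

Step 14
Reactants: 23 syn-aldol adduct
Product: 24 (1S,2R)-2-[3-(benzyloxy)-2,4-dimethoxyphenyl]-1-{(2S,4S)-5,7-bis(benzyloxy)-2-[4-(benzyloxy)phenyl]-4-hydroxychroman-6-yl}propane-1,3-diol
Conditions: LiBH4, MeOH (1 equiv), THF, 0 °C → rt
Reagents that add atoms: none
Why: Hydride reduction cleaves the imide to the primary alcohol and, by axial attack, converts the chromanone carbonyl into the 2,4-cis flavan-4-ol, a temporary centre (any 4-epimer converges in step 16) that shields the flavanone C2 from the base of step 15.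

Step 15
Reactants: 24 triol
Product: 26 (2S,4S)-5,7-bis(benzyloxy)-6-{(2S,3R)-3-[3-(benzyloxy)-2,4-dimethoxyphenyl]oxetan-2-yl}-2-[4-(benzyloxy)phenyl]chroman-4-ol (cis-oxetane), via primary tosylate 25 (not isolated)
Conditions: TsCl, Et3N, DMAP (cat.), CH2Cl2, 0 °C; solvent exchange; NaH, THF, 0 → 40 °C
Reagents that add atoms: none
Why: Selective sulfonylation of the primary hydroxyl followed by intramolecular Williamson etherification (4-exo-tet) by the neighbouring benzylic alkoxide, with retention at both stereocentres, which gives the cis-2,3-diaryloxetane.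

Step 16
Reactants: 26 oxetane flavan-4-ol
Product: 27 (2S)-5,7-bis(benzyloxy)-6-{(2S,3R)-3-[3-(benzyloxy)-2,4-dimethoxyphenyl]oxetan-2-yl}-2-[4-(benzyloxy)phenyl]chroman-4-one
Conditions: Dess–Martin periodinane, NaHCO3, CH2Cl2, 0 °C → rt
Reagents that add atoms: none
Why: Dess–Martin oxidation of the only remaining hydroxyl restores the flavanone carbonyl, the bicarbonate buffer protecting the acid-labile 2-aryloxetane.

Step 17
Reactants: 27 oxetane ketone; 7 4-(benzyloxy)-2-chloro-6-(trimethylsilyl)phenyl trifluoromethanesulfonate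
Product: 31 (2S)-5,7-bis(benzyloxy)-6-{(3R,4R)-7-(benzyloxy)-3-[3-(benzyloxy)-2,4-dimethoxyphenyl]-5-chlorochroman-4-yl}-2-[4-(benzyloxy)phenyl]chroman-4-one (3,4-trans), via aryne 28 (not isolated), via oxetanium aryl anion 29 (not isolated), via ring-opened zwitterion 30 (not isolated)
Conditions: 7 (2.5 equiv, slow addition), CsF, MeCN/toluene (1:1), 0 °C → rt
Reagents that add atoms: none
Why: Proposed new method: fluoride-induced 1,2-elimination of 7 gives aryne 28, whose chlorine beside the triple bond polarises and distorts it so that the oxetane oxygen of 27, the only strongly Lewis-basic and unhindered heteroatom left, should add at the aryne carbon distal to chlorine (the weak opposing inductive effect of the remote benzyloxy group being overridden) and leave the carbanion ortho to chlorine in oxetanium ylide 29. The strained oxetanium then ionises at its benzylic C–O bond, because that carbon carries flavanone ring A with two ortho oxygens and one para oxygen, and ion pair 30 collapses by attack of the aryl anion on the cationic carbon (6-exo-trig with respect to the exocyclic quinone-methide-type C=C), which closes the dihydropyran ring and completes a formal insertion of the aryne into the C–O σ-bond. The closest known reaction type is the insertion of arynes into the benzylic C–O bond of aryl epoxides, which gives 2,3-dihydrobenzofurans, within the wider family of aryne σ-bond insertions; the homologous ring expansion of an oxetane to a chroman is the proposed extension. The new C4 stereocentre is controlled by the C3 stereocentre: the planar cation is attacked anti to the C3 aryl group through a half-chair with both aryl groups pseudo-equatorial, so the 3,4-trans chroman is expected whatever the configuration of the ionised oxetane carbon (its CIP descriptor is R only because chlorine outranks oxygen, and becomes S in 32 without change of geometry). The step needs regioselectivity on the aryne (secured by chlorine), cleavage of the benzylic and not the CH2–O bond (secured by the electron-rich aryl group) and integrity of the flavanone C2 centre (mild, aprotic fluoride conditions); chlorine is chosen over bromine because an ortho-chloroaryl anion expels halide more slowly.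

Step 18
Reactants: 31 protected 5-chloro-4-arylisoflavan
Product: 32 (2S)-5,7-dihydroxy-6-[(3R,4S)-7-hydroxy-3-(3-hydroxy-2,4-dimethoxyphenyl)chroman-4-yl]-2-(4-hydroxyphenyl)chroman-4-one
Conditions: H2 (1 atm), Pd/C, NaOAc, EtOAc/MeOH, rt
Reagents that add atoms: none
Why: Heterogeneous hydrogenolysis of the five benzyl ethers and hydrodechlorination of the aryl chloride in one operation, the acetate buffer taking up HCl so that neither acid nor amine base endangers the flavanone C2 centre.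

## Compound list

1 | 4-(benzyloxy)phenol | Oc1ccc(OCc2ccccc2)cc1 | starting material
2 | 4-(benzyloxy)-2-chlorophenol | Oc1ccc(OCc2ccccc2)cc1Cl | intermediate
3 | 4-(benzyloxy)-2-bromo-6-chlorophenol | Oc1c(Br)cc(OCc2ccccc2)cc1Cl | intermediate
4 | [4-(benzyloxy)-2-bromo-6-chlorophenoxy]trimethylsilane | C[Si](C)(C)Oc1c(Br)cc(OCc2ccccc2)cc1Cl | intermediate
5 | {5-(benzyloxy)-3-chloro-2-[(trimethylsilyl)oxy]phenyl}lithium | C[Si](C)(C)Oc1c([Li])cc(OCc2ccccc2)cc1Cl | intermediate
6 | lithium 4-(benzyloxy)-2-chloro-6-(trimethylsilyl)phenoxide | [Li+].[O-]c1c(Cl)cc(OCc2ccccc2)cc1[Si](C)(C)C | intermediate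
7 | 4-(benzyloxy)-2-chloro-6-(trimethylsilyl)phenyl trifluoromethanesulfonate | C[Si](C)(C)c1cc(OCc2ccccc2)cc(Cl)c1OS(=O)(=O)C(F)(F)F | intermediate
8 | 2,6-dimethoxyphenol | COc1cccc(OC)c1O | starting material
9 | 2-(benzyloxy)-1,3-dimethoxybenzene | COc1cccc(OC)c1OCc1ccccc1 | intermediate
10 | 3-(benzyloxy)-1-bromo-2,4-dimethoxybenzene | COc1ccc(Br)c(OC)c1OCc1ccccc1 | intermediate
11 | tert-butyl 2-[3-(benzyloxy)-2,4-dimethoxyphenyl]acetate | COc1ccc(CC(=O)OC(C)(C)C)c(OC)c1OCc1ccccc1 | intermediate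
12 | 2-[3-(benzyloxy)-2,4-dimethoxyphenyl]acetic acid | COc1ccc(CC(=O)O)c(OC)c1OCc1ccccc1 | intermediate
13 | (S)-4-benzyloxazolidin-2-one | O=C1N[C@@H](Cc2ccccc2)CO1 | starting material
14 | 2-[3-(benzyloxy)-2,4-dimethoxyphenyl]acetic pivalic anhydride | COc1ccc(CC(=O)OC(=O)C(C)(C)C)c(OC)c1OCc1ccccc1 | intermediate
15 | (S)-4-benzyl-3-{2-[3-(benzyloxy)-2,4-dimethoxyphenyl]acetyl}oxazolidin-2-one | COc1ccc(CC(=O)N2[C@@H](Cc3ccccc3)COC2=O)c(OC)c1OCc1ccccc1 | intermediate
16 | (2S)-naringenin, (2S)-5,7-dihydroxy-2-(4-hydroxyphenyl)chroman-4-one | O=C1C[C@@H](c2ccc(O)cc2)Oc2cc(O)cc(O)c12 | starting material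
17 | (2S)-7-(benzyloxy)-2-[4-(benzyloxy)phenyl]-5-hydroxychroman-4-one | O=C1C[C@@H](c2ccc(OCc3ccccc3)cc2)Oc2cc(OCc3ccccc3)cc(O)c12 | intermediate
18 | (2S)-7-(benzyloxy)-2-[4-(benzyloxy)phenyl]-5-hydroxy-6-iodochroman-4-one | O=C1C[C@@H](c2ccc(OCc3ccccc3)cc2)Oc2cc(OCc3ccccc3)c(I)c(O)c12 | intermediate
19 | (2S)-5,7-bis(benzyloxy)-2-[4-(benzyloxy)phenyl]-6-iodochroman-4-one | O=C1C[C@@H](c2ccc(OCc3ccccc3)cc2)Oc2cc(OCc3ccccc3)c(I)c(OCc3ccccc3)c12 | intermediate
20 | (2S)-5,7-bis(benzyloxy)-2-[4-(benzyloxy)phenyl]-4-oxochroman-6-carbaldehyde | O=C1C[C@@H](c2ccc(OCc3ccccc3)cc2)Oc2cc(OCc3ccccc3)c(C=O)c(OCc3ccccc3)c12 | intermediate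
21 | (S)-4-benzyl-3-{(Z)-2-[3-(benzyloxy)-2,4-dimethoxyphenyl]-1-[(dibutylboryl)oxy]vinyl}oxazolidin-2-one (boron enolate of 15) | CCCCB(CCCC)O/C(=C\c1ccc(OC)c(OCc2ccccc2)c1OC)N1[C@@H](Cc2ccccc2)COC1=O | intermediate
22 | O-dibutylboryl aldolate of 23 | O=C(N1[C@@H](Cc2ccccc2)COC1=O)[C@@H](c1ccc(OC)c(OCc2ccccc2)c1OC)[C@H](OB(CCCC)CCCC)c1c(OCc2ccccc2)cc2O[C@H](c3ccc(OCc4ccccc4)cc3)CC(=O)c2c1OCc1ccccc1 | intermediate
23 | (4S)-4-benzyl-3-[(2S,3S)-2-[3-(benzyloxy)-2,4-dimethoxyphenyl]-3-{(2S)-5,7-bis(benzyloxy)-2-[4-(benzyloxy)phenyl]-4-oxochroman-6-yl}-3-hydroxypropanoyl]oxazolidin-2-one | O=C(N1[C@@H](Cc2ccccc2)COC1=O)[C@@H](c1ccc(OC)c(OCc2ccccc2)c1OC)[C@H](O)c1c(OCc2ccccc2)cc2O[C@H](c3ccc(OCc4ccccc4)cc3)CC(=O)c2c1OCc1ccccc1 | intermediate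
24 | (1S,2R)-2-[3-(benzyloxy)-2,4-dimethoxyphenyl]-1-{(2S,4S)-5,7-bis(benzyloxy)-2-[4-(benzyloxy)phenyl]-4-hydroxychroman-6-yl}propane-1,3-diol | OC[C@@H](c1ccc(OC)c(OCc2ccccc2)c1OC)[C@H](O)c1c(OCc2ccccc2)cc2O[C@H](c3ccc(OCc4ccccc4)cc3)C[C@H](O)c2c1OCc1ccccc1 | intermediate
25 | (2R,3S)-2-[3-(benzyloxy)-2,4-dimethoxyphenyl]-3-{(2S,4S)-5,7-bis(benzyloxy)-2-[4-(benzyloxy)phenyl]-4-hydroxychroman-6-yl}-3-hydroxypropyl 4-methylbenzenesulfonate | Cc1ccc(S(=O)(=O)OC[C@@H](c2ccc(OC)c(OCc3ccccc3)c2OC)[C@H](O)c2c(OCc3ccccc3)cc3O[C@H](c4ccc(OCc5ccccc5)cc4)C[C@H](O)c3c2OCc2ccccc2)cc1 | intermediate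
26 | (2S,4S)-5,7-bis(benzyloxy)-6-{(2S,3R)-3-[3-(benzyloxy)-2,4-dimethoxyphenyl]oxetan-2-yl}-2-[4-(benzyloxy)phenyl]chroman-4-ol (cis-oxetane) | C1O[C@H](c2c(OCc3ccccc3)cc3O[C@H](c4ccc(OCc5ccccc5)cc4)C[C@H](O)c3c2OCc2ccccc2)[C@@H]1c1ccc(OC)c(OCc2ccccc2)c1OC | intermediate
27 | (2S)-5,7-bis(benzyloxy)-6-{(2S,3R)-3-[3-(benzyloxy)-2,4-dimethoxyphenyl]oxetan-2-yl}-2-[4-(benzyloxy)phenyl]chroman-4-one (cis-oxetane) | C1O[C@H](c2c(OCc3ccccc3)cc3O[C@H](c4ccc(OCc5ccccc5)cc4)CC(=O)c3c2OCc2ccccc2)[C@@H]1c1ccc(OC)c(OCc2ccccc2)c1OC | intermediate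
28 | 5-(benzyloxy)-3-chlorobenzyne (5-(benzyloxy)-3-chloro-1,2-didehydrobenzene) | ClC1=CC(OCc2ccccc2)=CC#C1 | intermediate
29 | oxetanium ylide from 27 and 28: O-[5-(benzyloxy)-3-chlorophenyl-2-ide]oxetanium zwitterion, carbanion ortho to O+ and Cl, oxetane carbons as in 27 | C1[O+](c2cc(OCc3ccccc3)cc(Cl)[c-]2)[C@H](c2c(OCc3ccccc3)cc3O[C@H](c4ccc(OCc5ccccc5)cc4)CC(=O)c3c2OCc2ccccc2)[C@@H]1c1ccc(OC)c(OCc2ccccc2)c1OC | intermediate
30 | ring-opened zwitterion: 2-aryloxyaryl anion and flavanon-6-yl-stabilised benzylic cation, aryl-bearing carbon configured as in 27 | [c-]1c(Cl)cc(OCc2ccccc2)cc1OC[C@@H](c1ccc(OC)c(OCc2ccccc2)c1OC)[CH+]c1c(OCc2ccccc2)cc2O[C@H](c3ccc(OCc4ccccc4)cc3)CC(=O)c2c1OCc1ccccc1 | intermediate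
31 | (2S)-5,7-bis(benzyloxy)-6-{(3R,4R)-7-(benzyloxy)-3-[3-(benzyloxy)-2,4-dimethoxyphenyl]-5-chlorochroman-4-yl}-2-[4-(benzyloxy)phenyl]chroman-4-one (3,4-trans) | COc1ccc([C@@H]2COc3cc(OCc4ccccc4)cc(Cl)c3[C@H]2c2c(OCc3ccccc3)cc3c(c2OCc2ccccc2)C(=O)C[C@@H](c2ccc(OCc4ccccc4)cc2)O3)c(OC)c1OCc1ccccc1 | intermediate
32 | (2S)-5,7-dihydroxy-6-[(3R,4S)-7-hydroxy-3-(3-hydroxy-2,4-dimethoxyphenyl)chroman-4-yl]-2-(4-hydroxyphenyl)chroman-4-one (3,4-trans) | COc1ccc([C@@H]2COc3cc(O)ccc3[C@H]2c2c(O)cc3c(c2O)C(=O)C[C@@H](c2ccc(O)cc2)O3)c(OC)c1O | target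

## Step count and risks

Total step count: 18. Longest linear sequence: 11 steps (steps 4–8, then 13–18).

Steps most likely to fail:

1. Step 17 (proposed new method). The ion pair may lose a proton from C3 instead of collapsing. The aryne may be consumed by fluoride or by a benzyl ether oxygen before the hindered oxetane oxygen reaches it. The ortho-chloroaryl anion may expel chloride. Fluoride may open the flavanone by retro-oxa-Michael reaction and so erode C2. The fallback uses known chemistry, sets out from 27 and comes back at 32. Acid-catalysed methanolysis of the 2-aryloxetane at its benzylic carbon (PPTS, MeOH/CH2Cl2, 0 °C) should give the γ-hydroxy benzylic methyl ether (2S)-5,7-bis(benzyloxy)-6-{(2R)-2-[3-(benzyloxy)-2,4-dimethoxyphenyl]-3-hydroxy-1-methoxypropyl}-2-[4-(benzyloxy)phenyl]chroman-4-one F1 (both epimers at the methoxy carbon are usable). Mitsunobu etherification of its primary hydroxyl with 3-(benzyloxy)phenol (PPh3, DIAD, THF) should give the aryl ether (2S)-5,7-bis(benzyloxy)-6-{(2R)-2-[3-(benzyloxy)-2,4-dimethoxyphenyl]-3-[3-(benzyloxy)phenoxy]-1-methoxypropyl}-2-[4-(benzyloxy)phenyl]chroman-4-one F2. BF3·OEt2 in CH2Cl2 at −40 °C then ionises the benzylic methyl ether, and the cation should close onto the resorcinol-type ring ortho to the ether oxygen and para to the benzyloxy group (intramolecular Friedel–Crafts alkylation, anti to the C3 aryl group). This gives the chlorine-free 3,4-trans isoflavan (2S)-5,7-bis(benzyloxy)-6-{(3R,4S)-7-(benzyloxy)-3-[3-(benzyloxy)-2,4-dimethoxyphenyl]chroman-4-yl}-2-[4-(benzyloxy)phenyl]chroman-4-one F3. Hydrogenolysis as in step 18, without NaOAc, then gives 32.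

2. Step 15. The γ-sulfonyloxy alkoxide may undergo Grob fragmentation to an aldehyde and a styrene, or the sulfonate may be lost by E2 elimination at the benzylic C–H, faster than the strained and crowded four-membered ring closes. The fallback sets out from 24 and comes back at 32. The 1,3-diol is tied up with 2,2-dimethoxypropane and PPTS as the acetonide (2S,4S)-5,7-bis(benzyloxy)-6-{(4S,5R)-5-[3-(benzyloxy)-2,4-dimethoxyphenyl]-2,2-dimethyl-1,3-dioxan-4-yl}-2-[4-(benzyloxy)phenyl]chroman-4-ol F4. The flavan-4-ol is oxidised (Dess–Martin periodinane, NaHCO3) to the acetonide ketone (2S)-5,7-bis(benzyloxy)-6-{(4S,5R)-5-[3-(benzyloxy)-2,4-dimethoxyphenyl]-2,2-dimethyl-1,3-dioxan-4-yl}-2-[4-(benzyloxy)phenyl]chroman-4-one F5. Acid-catalysed methanolysis (PPTS, MeOH) releases the primary alcohol and exchanges the benzylic oxygen for methoxy, giving the γ-hydroxy benzylic methyl ether F1. The sequence then runs on through the aryl ether F2 and the chlorine-free isoflavan F3 as described under 1.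

3. Step 18. Hydrodechlorination may lag behind debenzylation, and long exposure may hydrogenolyse the benzylic C2–O bond or reduce the carbonyl of the flavanone. The fallback sets out from 31 and comes back at 32. Lewis-acid debenzylation with BCl3 and pentamethylbenzene (CH2Cl2, −78 °C, aryl methyl ethers retained) should give the chloro pentaphenol (2S)-6-[(3R,4R)-5-chloro-7-hydroxy-3-(3-hydroxy-2,4-dimethoxyphenyl)chroman-4-yl]-5,7-dihydroxy-2-(4-hydroxyphenyl)chroman-4-one F6. The single remaining C–Cl bond is then cleaved by brief catalytic transfer hydrogenolysis (Pd/C, HCO2NH4, MeOH, rt).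

Further compounds
F1 | step 17 | (2S)-5,7-bis(benzyloxy)-6-{(2R)-2-[3-(benzyloxy)-2,4-dimethoxyphenyl]-3-hydroxy-1-methoxypropyl}-2-[4-(benzyloxy)phenyl]chroman-4-one | OC[C@@H](c1ccc(OC)c(OCc2ccccc2)c1OC)C(OC)c1c(OCc2ccccc2)cc2O[C@H](c3ccc(OCc4ccccc4)cc3)CC(=O)c2c1OCc1ccccc1
F2 | step 17 | (2S)-5,7-bis(benzyloxy)-6-{(2R)-2-[3-(benzyloxy)-2,4-dimethoxyphenyl]-3-[3-(benzyloxy)phenoxy]-1-methoxypropyl}-2-[4-(benzyloxy)phenyl]chroman-4-one | O(C[C@@H](c1ccc(OC)c(OCc2ccccc2)c1OC)C(OC)c1c(OCc2ccccc2)cc2O[C@H](c3ccc(OCc4ccccc4)cc3)CC(=O)c2c1OCc1ccccc1)c1cccc(OCc2ccccc2)c1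
F3 | step 17 | (2S)-5,7-bis(benzyloxy)-6-{(3R,4S)-7-(benzyloxy)-3-[3-(benzyloxy)-2,4-dimethoxyphenyl]chroman-4-yl}-2-[4-(benzyloxy)phenyl]chroman-4-one | COc1ccc([C@@H]2COc3cc(OCc4ccccc4)ccc3[C@H]2c2c(OCc3ccccc3)cc3c(c2OCc2ccccc2)C(=O)C[C@@H](c2ccc(OCc4ccccc4)cc2)O3)c(OC)c1OCc1ccccc1
F4 | step 15 | (2S,4S)-5,7-bis(benzyloxy)-6-{(4S,5R)-5-[3-(benzyloxy)-2,4-dimethoxyphenyl]-2,2-dimethyl-1,3-dioxan-4-yl}-2-[4-(benzyloxy)phenyl]chroman-4-ol | CC1(C)OC[C@@H](c2ccc(OC)c(OCc3ccccc3)c2OC)[C@@H](c2c(OCc3ccccc3)cc3O[C@H](c4ccc(OCc5ccccc5)cc4)C[C@H](O)c3c2OCc2ccccc2)O1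
F5 | step 15 | (2S)-5,7-bis(benzyloxy)-6-{(4S,5R)-5-[3-(benzyloxy)-2,4-dimethoxyphenyl]-2,2-dimethyl-1,3-dioxan-4-yl}-2-[4-(benzyloxy)phenyl]chroman-4-one | CC1(C)OC[C@@H](c2ccc(OC)c(OCc3ccccc3)c2OC)[C@@H](c2c(OCc3ccccc3)cc3O[C@H](c4ccc(OCc5ccccc5)cc4)CC(=O)c3c2OCc2ccccc2)O1
F6 | step 18 | (2S)-6-[(3R,4R)-5-chloro-7-hydroxy-3-(3-hydroxy-2,4-dimethoxyphenyl)chroman-4-yl]-5,7-dihydroxy-2-(4-hydroxyphenyl)chroman-4-one | COc1ccc([C@@H]2COc3cc(O)cc(Cl)c3[C@H]2c2c(O)cc3c(c2O)C(=O)C[C@@H](c2ccc(O)cc2)O3)c(OC)c1O
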